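A flask is slow here when its by-product has not had time to multiply.

    substrate + coupling partner + by-product → target + 2 by-product (k1 = 45 /M²/h, Ea1 = 61.0 kJ/mol)
    substrate + coupling partner → target + by-product (k2 = 0.23 /M/h, Ea2 = 66.0 kJ/mol)
    solid reagent ⇌ coupling partner, rate k3*(cs3 - [coupling partner]) while solid is left; crystals form when [coupling partner] > cs3 (cs3 = 25 mM, k3 = 2.9 /h)
    target → over-reaction product (k4 = 1.7 × 10⁻⁴ /h, Ea4 = 108 kJ/mol)
    substrate ⇌ dormant form (K5 = 6.8, k5 = 2.5 /h, Ea5 = 89.0 kJ/mol, ΔH5 = −6.00 kJ/mol)
    (constants at 20 °C)
the same everywhere: substrate 0.10 M; solid reagent 0.120 M; time 12 h

| run | temperature |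
|---|---|
| epsilon | −10 °C |
| theta | 80 °C |
| alpha | 50 °C |
| eta | 20 °C |
- the flask with the highest amount of target, in percent of the substrate charged ("all alike" if they lie within 1.5 percentage points) (epsilon / theta / alpha / eta / all alike)
- final target, as a percentage of the substrate charged, in epsilon
- final target, as a percentage of the substrate charged, in theta
- final target, as a percentage of the substrate charged, in alpha
- final target, as a percentage of the substrate charged, in eta
- solid reagent is a solid; its amount is given per volume of the solution
- the list of constants is for 20 °C, to be carried to other temperatures by the activation energies and enthalpies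
- at the start none of the solid reagent is in solution

Our reckoning sets two times against each other: the run, 12 h, and the growth time of by-product.

1. The solution nears saturation with a time constant of about 0.345 h, far shorter than the run, so [coupling partner] sits near 25 mM while solid stands.

2. In alpha, substrate and dormant form relax in 0.473 min, far shorter than the run, so free substrate is one part in 6.41 of the pool.

3. The first step is autocatalysis, pseudo-first-order in by-product. The time in which it multiplies [by-product] by e at the full pool is 5.58 h in alpha: the growth time. The second step supplies the seed, and the two steps are equal at [by-product] = 6.18 mM. Growth follows that level times (e^(t/growth time) − 1).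

4. Round one, with the pool held full, gives 46.9 mM in alpha, half the charge, so the pool cannot be held full.

5. Round two uses the mean pool, the charge less half of that figure. The growth time stretches to 7.29 h, and alpha gives 25.9% target.

6. In theta the growth time is 0.693 h and the charge is used in about 1.87 h. But target then falls at 0.316 /h, leaving 4.06%. In eta the growth time is 69.3 h, longer than the run. For epsilon, the second step over the full charge gives roughly 0.315%. We commit to alpha.

The forecast says theta, “leaving theta highest by only a modest margin”: 5.5% there, 3.1% in alpha (from 2.3% to 4.2%), 1.1% in eta, 0.25% in epsilon. We part from it at alpha.

The simulation gives alpha: 29.0% there, against 6.09% in theta, 1.03% in eta and 0.251% in epsilon. At 12.0 h, alpha makes target 14.2 times faster than it uses it up. The growth time 5.58 h, carried to 6.00 h, gives 11.9 mM of by-product in alpha, against a reading of 9.78 mM.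

For the alpha recipe run at 35 °C, the growth time becomes 18.5 h, longer than the run, and round one gives 5.16% target. The simulated neighbour holds 4.76%.

The numbers of this flask stand for no real mixture, and the outcome is calculated.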